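**Plan**

Rings are lettered A (2,4,6-trioxygenated end) to G (3,4,5-trioxygenated end). In rings B, C, E, F and G, C1 is the ether carbon flanked by two CH positions and C4 the oxygenated carbon flanked by two oxygenated carbons. In ring D, D1 carries the oxygen to ring C, D2 is CH and D6 carries the oxygen to ring E.
Retrosynthesis: the 17 O–H bonds go back to O–CH3. The E1–O, F1–O and G1–O bonds are then cut by putting CO back in. This is possible because E1, F1 and G1 each lie para to a ring oxygen (E4, F4, G4) between two CH carbons, which is the position of the carboxyl carbon in syringic acid (rings E and F) and in 3,4,5-trimethoxybenzoic acid (ring G, used as its chloride). The D6–O acyl bond is cut last, giving a ring A–D phenol and a G–F–E depside acid.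
Forward: rings B and C are added to 2,4,6-trimethoxyphenol by fluoride displacement followed by Dakin-type oxidation, and ring D by Ullmann coupling and a third oxidation. The depside acid is built separately from the G end and acylates the D6 hydroxyl. Triple loss of CO then gives the permethylated heptamer, and BBr3 frees the 17 phenols.
Stereochemistry: none. The target is achiral, with no stereocentre or stereogenic axis to set.

Key step: step 14

Assumptions: 4-fluoro-2,6-dimethoxybenzaldehyde, 5-bromo-1,2,3-trimethoxybenzene and 3,4,5-trimethoxybenzoyl chloride are taken as catalogue compounds. The three ester groups of the key-step substrate may lose CO in any order, all orders ending in the same heptamer; the two non-isolated intermediates are drawn for loss from the chain end inward.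

**Step 1**
Reactants: 1 (2,4,6-trimethoxyphenol); 2 (4-fluoro-2,6-dimethoxybenzaldehyde)
Product: 3 ring A–B aldehyde [2,6-dimethoxy-4-(2,4,6-trimethoxyphenoxy)benzaldehyde]
Conditions: Cs2CO3, DMSO, 110 °C, argon
Reagents that add atoms: none
Why: Nucleophilic aromatic substitution by addition–elimination: the cesium phenoxide of 1 attacks C4 of 2, the para-formyl group stabilises the Meisenheimer intermediate and fluoride leaves, a reaction type well documented for 2,6-dimethoxyphenoxides and 4-fluorobenzaldehydes.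

**Step 2**
Reactants: 3 (ring A–B aldehyde)
Product: 5 ring A–B phenol [2,6-dimethoxy-4-(2,4,6-trimethoxyphenoxy)phenol], via ring A–B aryl formate 4 (not isolated)
Conditions: mCPBA, CH2Cl2, 0 °C to rt; aq. NaHCO3 wash; then K2CO3 (cat.), MeOH, rt, argon
Reagents that add atoms: mCPBA, OOC(=O)c1cccc(Cl)c1
Why: Baeyer–Villiger (Dakin-type) oxidation: in the peracid adduct the electron-rich 2,6-dimethoxyaryl group migrates in preference to hydrogen, and the formate 4, which protects the new hydroquinone monoether from over-oxidation, is methanolysed only after the oxidant has been removed.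

**Step 3**
Reactants: 5 (ring A–B phenol); 2 (4-fluoro-2,6-dimethoxybenzaldehyde)
Product: 6 ring A–C aldehyde [4-[2,6-dimethoxy-4-(2,4,6-trimethoxyphenoxy)phenoxy]-2,6-dimethoxybenzaldehyde]
Conditions: Cs2CO3, DMSO, 110 °C, argon
Reagents that add atoms: none
Why: Same addition–elimination as in step 1, since the phenoxide of 5 has the same 2,6-dimethoxy environment as that of 1 and attacks the unhindered, formyl-activated C4 of 2.

**Step 4**
Reactants: 6 (ring A–C aldehyde)
Product: 8 ring A–C phenol [4-[2,6-dimethoxy-4-(2,4,6-trimethoxyphenoxy)phenoxy]-2,6-dimethoxyphenol], via ring A–C aryl formate 7 (not isolated)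
Conditions: mCPBA, CH2Cl2, 0 °C to rt; aq. NaHCO3 wash; then K2CO3 (cat.), MeOH, rt, argon
Reagents that add atoms: mCPBA, OOC(=O)c1cccc(Cl)c1
Why: Baeyer–Villiger (Dakin-type) oxidation as in step 2, the formyl group again sitting between two methoxy groups on a ring carbon well suited to aryl migration.

**Step 5**
Reactants: 9 (5-bromo-1,2,3-trimethoxybenzene)
Product: 11 6-bromo-2,3,4-trimethoxybenzaldehyde, via α-chloro ether 10 (not isolated)
Conditions: Cl2CHOMe, TiCl4, CH2Cl2, −10 to 0 °C; then ice-water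
Reagents that add atoms: dichloromethyl methyl ether, COC(Cl)Cl (formyl carbon); water, O (carbonyl oxygen)
Why: Rieche formylation: the TiCl4-activated dichloromethyl methyl ether attacks C4 of 9 (C4 and C6 are equivalent and are the only free positions, each ortho and para to a methoxy group), and aqueous work-up hydrolyses the α-chloro ether 10 to the aldehyde.

**Step 6**
Reactants: 8 (ring A–C phenol); 11 (6-bromo-2,3,4-trimethoxybenzaldehyde)
Product: 12 ring A–D aldehyde [6-{4-[2,6-dimethoxy-4-(2,4,6-trimethoxyphenoxy)phenoxy]-2,6-dimethoxyphenoxy}-2,3,4-trimethoxybenzaldehyde]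
Conditions: CuI (10 mol%), picolinic acid (20 mol%), K3PO4, DMSO, 90 °C, rigorously degassed, argon
Reagents that add atoms: none
Why: Ullmann diaryl ether synthesis: the ortho-formyl group accelerates copper insertion into the C–Br bond of 11 and the CuI–picolinic acid system is known to couple doubly ortho-substituted phenols, while strict exclusion of air protects the oxidisable phenoxide of 8.

**Step 7**
Reactants: 12 (ring A–D aldehyde)
Product: 14 ring A–D phenol with free D6 hydroxyl [6-{4-[2,6-dimethoxy-4-(2,4,6-trimethoxyphenoxy)phenoxy]-2,6-dimethoxyphenoxy}-2,3,4-trimethoxyphenol], via ring A–D aryl formate 13 (not isolated)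
Conditions: mCPBA, CH2Cl2, 0 °C to rt; aq. NaHCO3 wash; then K2CO3 (cat.), MeOH, rt, argon
Reagents that add atoms: mCPBA, OOC(=O)c1cccc(Cl)c1
Why: Baeyer–Villiger (Dakin-type) oxidation as in steps 2 and 4; the migrating ring D carbon is ortho and para to oxygen substituents, so aryl migration is favoured over hydride migration and the D6 hydroxyl appears between the aryloxy and methoxy groups.

**Step 8**
Reactants: 15 (syringic acid)
Product: 16 benzyl syringate [benzyl 4-hydroxy-3,5-dimethoxybenzoate]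
Conditions: BnBr, KHCO3, DMF, 40 °C
Reagents that add atoms: benzyl bromide, BrCc1ccccc1
Why: Chemoselective carboxylate O-alkylation (SN2 ester formation): KHCO3 deprotonates only the carboxylic acid, so benzyl bromide esterifies it and the less acidic, doubly flanked phenol stays free.

**Step 9**
Reactants: 16 (benzyl syringate); 17 (3,4,5-trimethoxybenzoyl chloride)
Product: 18 G–F depside benzyl ester [benzyl 3,5-dimethoxy-4-[(3,4,5-trimethoxybenzoyl)oxy]benzoate]
Conditions: Et3N, DMAP (cat.), CH2Cl2, 0 °C to rt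
Reagents that add atoms: none
Why: Acylation of a phenol by an acid chloride under DMAP nucleophilic catalysis (Einhorn-type conditions), which is routine for 2,6-dimethoxyphenols.

**Step 10**
Reactants: 18 (G–F depside benzyl ester)
Product: 19 G–F depside acid [3,5-dimethoxy-4-[(3,4,5-trimethoxybenzoyl)oxy]benzoic acid]
Conditions: H2 (1 atm), 10% Pd/C, EtOAc, rt
Reagents that add atoms: none
Why: Catalytic hydrogenolysis of the benzyl ester over Pd/C; the aryl ester and the aryl methyl ethers are inert under these conditions.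

**Step 11**
Reactants: 19 (G–F depside acid); 16 (benzyl syringate)
Product: 21 G–F–E tridepside benzyl ester [benzyl 4-({3,5-dimethoxy-4-[(3,4,5-trimethoxybenzoyl)oxy]benzoyl}oxy)-3,5-dimethoxybenzoate], via depside acid chloride 20 (not isolated)
Conditions: (COCl)2, DMF (cat.), CH2Cl2, 0 °C to rt, evaporate; then 16, Et3N, DMAP (cat.), CH2Cl2, 0 °C to rt
Reagents that add atoms: none
Why: Oxalyl chloride under DMF (Vilsmeier-type) catalysis converts the acid into its chloride without touching the aryl ester, and the chloride acylates the hindered phenol of a second molecule of 16 as in step 9.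

**Step 12**
Reactants: 21 (G–F–E tridepside benzyl ester)
Product: 22 G–F–E tridepside acid [4-({3,5-dimethoxy-4-[(3,4,5-trimethoxybenzoyl)oxy]benzoyl}oxy)-3,5-dimethoxybenzoic acid]
Conditions: H2 (1 atm), 10% Pd/C, EtOAc/THF, rt
Reagents that add atoms: none
Why: Hydrogenolysis of the benzyl ester as in step 10; the two aryl esters are stable to H2 over Pd/C.

**Step 13**
Reactants: 22 (G–F–E tridepside acid); 14 (ring A–D phenol)
Product: 24 ring A–D tetramer acylated on the D6 oxygen by the syringoyl–syringoyl–3,4,5-trimethoxybenzoyl chain, via tridepside acid chloride 23 (not isolated)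
Conditions: (COCl)2, DMF (cat.), CH2Cl2, 0 °C to rt, evaporate; then 14, Et3N, DMAP (cat.), CH2Cl2, 0 °C to rt
Reagents that add atoms: none
Why: Acid chloride formation and DMAP-catalysed phenol acylation as in step 11; the acid chloride is far more electrophilic than the internal aryl esters, so the D6 phenoxide should be acylated before ester exchange can occur.

**Step 14**
Reactants: 24 (D6-O-tridepside ester of the ring A–D tetramer)
Product: 27 permethylated heptamer (heptadeca-O-methyl ether of the target), via diester monoether 25 (not isolated), via monoester diether 26 (not isolated)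
Conditions: Ni(cod)2 (30 mol%), dcypt [3,4-bis(dicyclohexylphosphino)thiophene] (60 mol%), K3PO4 (4.5 equiv), mesitylene (0.02 M), 150 °C, slow argon sweep
Reagents that add atoms: none
Why: Proposed new method: at each of the three aryl ester groups, zerovalent nickel carrying the chelating, electron-rich dcypt should insert into the acyl C–O bond with the 2,6-dioxygenated aryloxide as leaving group, the aroyl nickel aryloxide should lose CO by aryl migration and dissociation of the carbonyl ligand, and C–O reductive elimination from the divalent aryl nickel aryloxide should join E1, F1 and G1 to the oxygens on D6, E4 and F4. The closest known reaction type is the nickel- or palladium-catalysed decarbonylative etherification of aryl esters with this ligand, established for azine- and other heteroarenecarboxylic acid aryl esters, together with the decarbonylative thioetherification of aryl thioesters; nitrogen-free benzoates and three esters in one substrate lie outside that scope. No ring is closed and no stereocentre is formed. The selectivity needed is insertion into the acyl C–O rather than the aryl C–O bond and loss of CO before aryloxides can exchange between chains; the phenolic nature of each ester, the bulky bisphosphine, the inductively withdrawing meta-methoxy groups on every aroyl ring, high dilution and the argon sweep that removes CO should secure it. Because every ester gives the same ether whatever the order of reaction, partly converted material can be resubmitted to the same conditions.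

**Step 15**
Reactants: 27 (permethylated heptamer)
Product: 28 target CNP0304148.0 (the heptadecahydroxy heptamer)
Conditions: BBr3 (1 M in CH2Cl2, 3 equiv per OMe), CH2Cl2, −78 °C to rt, argon; then degassed ice-water
Reagents that add atoms: none
Why: Lewis acid ether cleavage: BBr3 binds each methoxy oxygen and bromide removes the methyl group by SN2 attack, whereas the diaryl ether bonds, which offer no sp3 carbon, survive.

**Compound list**

1 | 2,4,6-trimethoxyphenol | COc1cc(OC)c(O)c(OC)c1 | starting material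
2 | 4-fluoro-2,6-dimethoxybenzaldehyde | COc1cc(F)cc(OC)c1C=O | starting material
3 | ring A–B aldehyde, 2,6-dimethoxy-4-(2,4,6-trimethoxyphenoxy)benzaldehyde | COc1cc(OC)c(Oc2cc(OC)c(C=O)c(OC)c2)c(OC)c1 | intermediate
4 | ring A–B aryl formate, 2,6-dimethoxy-4-(2,4,6-trimethoxyphenoxy)phenyl formate | COc1cc(OC)c(Oc2cc(OC)c(OC=O)c(OC)c2)c(OC)c1 | intermediate (not isolated)
5 | ring A–B phenol, 2,6-dimethoxy-4-(2,4,6-trimethoxyphenoxy)phenol | COc1cc(OC)c(Oc2cc(OC)c(O)c(OC)c2)c(OC)c1 | intermediate
6 | ring A–C aldehyde, 4-[2,6-dimethoxy-4-(2,4,6-trimethoxyphenoxy)phenoxy]-2,6-dimethoxybenzaldehyde | COc1cc(OC)c(Oc2cc(OC)c(Oc3cc(OC)c(C=O)c(OC)c3)c(OC)c2)c(OC)c1 | intermediate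
7 | ring A–C aryl formate | COc1cc(OC)c(Oc2cc(OC)c(Oc3cc(OC)c(OC=O)c(OC)c3)c(OC)c2)c(OC)c1 | intermediate (not isolated)
8 | ring A–C phenol, 4-[2,6-dimethoxy-4-(2,4,6-trimethoxyphenoxy)phenoxy]-2,6-dimethoxyphenol | COc1cc(OC)c(Oc2cc(OC)c(Oc3cc(OC)c(O)c(OC)c3)c(OC)c2)c(OC)c1 | intermediate
9 | 5-bromo-1,2,3-trimethoxybenzene | COc1cc(Br)cc(OC)c1OC | starting material
10 | α-chloro ether, 1-bromo-2-[chloro(methoxy)methyl]-3,4,5-trimethoxybenzene (racemic) | COC(Cl)c1c(Br)cc(OC)c(OC)c1OC | intermediate (not isolated)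
11 | 6-bromo-2,3,4-trimethoxybenzaldehyde | COc1cc(Br)c(C=O)c(OC)c1OC | intermediate
12 | ring A–D aldehyde, 6-{4-[2,6-dimethoxy-4-(2,4,6-trimethoxyphenoxy)phenoxy]-2,6-dimethoxyphenoxy}-2,3,4-trimethoxybenzaldehyde | COc1cc(OC)c(Oc2cc(OC)c(Oc3cc(OC)c(Oc4cc(OC)c(OC)c(OC)c4C=O)c(OC)c3)c(OC)c2)c(OC)c1 | intermediate
13 | ring A–D aryl formate | COc1cc(OC)c(Oc2cc(OC)c(Oc3cc(OC)c(Oc4cc(OC)c(OC)c(OC)c4OC=O)c(OC)c3)c(OC)c2)c(OC)c1 | intermediate (not isolated)
14 | ring A–D phenol (free OH on D6), 6-{4-[2,6-dimethoxy-4-(2,4,6-trimethoxyphenoxy)phenoxy]-2,6-dimethoxyphenoxy}-2,3,4-trimethoxyphenol | COc1cc(OC)c(Oc2cc(OC)c(Oc3cc(OC)c(Oc4cc(OC)c(OC)c(OC)c4O)c(OC)c3)c(OC)c2)c(OC)c1 | intermediate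
15 | syringic acid, 4-hydroxy-3,5-dimethoxybenzoic acid | COc1cc(C(=O)O)cc(OC)c1O | starting material
16 | benzyl syringate, benzyl 4-hydroxy-3,5-dimethoxybenzoate | COc1cc(C(=O)OCc2ccccc2)cc(OC)c1O | intermediate
17 | 3,4,5-trimethoxybenzoyl chloride | COc1cc(C(Cl)=O)cc(OC)c1OC | starting material
18 | G–F depside benzyl ester, benzyl 3,5-dimethoxy-4-[(3,4,5-trimethoxybenzoyl)oxy]benzoate | COc1cc(C(=O)Oc2c(OC)cc(C(=O)OCc3ccccc3)cc2OC)cc(OC)c1OC | intermediate
19 | G–F depside acid, 3,5-dimethoxy-4-[(3,4,5-trimethoxybenzoyl)oxy]benzoic acid | COc1cc(C(=O)Oc2c(OC)cc(C(=O)O)cc2OC)cc(OC)c1OC | intermediate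
20 | G–F depside acid chloride | COc1cc(C(=O)Oc2c(OC)cc(C(Cl)=O)cc2OC)cc(OC)c1OC | intermediate (not isolated)
21 | G–F–E tridepside benzyl ester | COc1cc(C(=O)Oc2c(OC)cc(C(=O)Oc3c(OC)cc(C(=O)OCc4ccccc4)cc3OC)cc2OC)cc(OC)c1OC | intermediate
22 | G–F–E tridepside acid | COc1cc(C(=O)Oc2c(OC)cc(C(=O)Oc3c(OC)cc(C(=O)O)cc3OC)cc2OC)cc(OC)c1OC | intermediate
23 | G–F–E tridepside acid chloride | COc1cc(C(=O)Oc2c(OC)cc(C(=O)Oc3c(OC)cc(C(Cl)=O)cc3OC)cc2OC)cc(OC)c1OC | intermediate (not isolated)
24 | ring A–D tetramer esterified on the D6 oxygen by the syringoyl–syringoyl–3,4,5-trimethoxybenzoyl chain | COc1cc(OC)c(Oc2cc(OC)c(Oc3cc(OC)c(Oc4cc(OC)c(OC)c(OC)c4OC(=O)c4cc(OC)c(OC(=O)c5cc(OC)c(OC(=O)c6cc(OC)c(OC)c(OC)c6)c(OC)c5)c(OC)c4)c(OC)c3)c(OC)c2)c(OC)c1 | intermediate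
25 | diester monoether (G1–O formed, two esters left) | COc1cc(OC)c(Oc2cc(OC)c(Oc3cc(OC)c(Oc4cc(OC)c(OC)c(OC)c4OC(=O)c4cc(OC)c(OC(=O)c5cc(OC)c(Oc6cc(OC)c(OC)c(OC)c6)c(OC)c5)c(OC)c4)c(OC)c3)c(OC)c2)c(OC)c1 | intermediate (not isolated)
26 | monoester diether (G1–O and F1–O formed, D6 ester left) | COc1cc(OC)c(Oc2cc(OC)c(Oc3cc(OC)c(Oc4cc(OC)c(OC)c(OC)c4OC(=O)c4cc(OC)c(Oc5cc(OC)c(Oc6cc(OC)c(OC)c(OC)c6)c(OC)c5)c(OC)c4)c(OC)c3)c(OC)c2)c(OC)c1 | intermediate (not isolated)
27 | permethylated heptamer (heptadeca-O-methyl ether of the target) | COc1cc(OC)c(Oc2cc(OC)c(Oc3cc(OC)c(Oc4cc(OC)c(OC)c(OC)c4Oc4cc(OC)c(Oc5cc(OC)c(Oc6cc(OC)c(OC)c(OC)c6)c(OC)c5)c(OC)c4)c(OC)c3)c(OC)c2)c(OC)c1 | intermediate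
28 | CNP0304148.0, heptadecahydroxy heptameric aryl ether | Oc1cc(O)c(Oc2cc(O)c(Oc3cc(O)c(Oc4cc(O)c(O)c(O)c4Oc4cc(O)c(Oc5cc(O)c(Oc6cc(O)c(O)c(O)c6)c(O)c5)c(O)c4)c(O)c3)c(O)c2)c(O)c1 | target

**Step count**

Total: 15 steps. Longest linear sequence: 9 steps (1, 2, 3, 4, 6, 7, 13, 14, 15).

**Steps most likely to fail**

Step 14. Insertion of nickel into the three nitrogen-free benzoates may be slow, and the CO set free may bind the zerovalent nickel, so the sequence may stall at partly decarbonylated esters. Aryloxides that leave the metal may also exchange between chains and scramble the oligomer length. The fallback uses only the reactions of steps 1 to 4, sets out from 14 and returns at 27. Phenol 14 displaces the fluoride of 2 (Cs2CO3, DMSO, 110 °C) to give the ring A–E aldehyde F1, which mCPBA converts by way of the ring A–E aryl formate F2 (K2CO3 cat., MeOH) into the ring A–E phenol F3. A second round with 2 gives the ring A–F aldehyde F4, the ring A–F aryl formate F5 and the ring A–F phenol F6. A third round gives the ring A–G aldehyde F7, the ring A–G aryl formate F8 and the ring A–G phenol F9, whose free G4 hydroxyl is methylated (MeI, K2CO3, acetone) to give 27.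

Step 15. Some of the 17 methyl ethers may stay uncleaved, and the 1,2,3-trihydroxylated rings D and G may be oxidised by air while the free polyphenol is purified. The fallback sets out from 27 and returns at 28. After the BBr3 treatment the crude polyphenol is acetylated without purification (Ac2O, pyridine, DMAP, rt) to the heptadecaacetate F10, which is stable to air and silica gel and can be separated from incompletely demethylated material. Acid-catalysed methanolysis (HCl in MeOH, argon, rt) then removes the acetyl groups and gives 28 without chromatography of the free phenol.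

Step 6. Copper may oxidise the p-aryloxyphenoxide of 8 by one-electron transfer, with loss of the ring A–B aryloxide and quinone formation, and coupling at the doubly ortho-substituted oxygen may be slow. The fallback removes the metal, sets out from 8 and returns at 12. Purchased 5-fluoro-1,2,3-trimethoxybenzene is formylated as in step 5, by way of the α-chloro ether F11, to 6-fluoro-2,3,4-trimethoxybenzaldehyde F12. The phenoxide of 8 then displaces the ortho-formyl-activated fluoride (Cs2CO3, DMSO, 130 °C, argon) in a copper-free nucleophilic aromatic substitution to give 12.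

**Further compounds**

F1 | step 14 | ring A–E aldehyde | COc1cc(OC)c(Oc2cc(OC)c(Oc3cc(OC)c(Oc4cc(OC)c(OC)c(OC)c4Oc4cc(OC)c(C=O)c(OC)c4)c(OC)c3)c(OC)c2)c(OC)c1
F2 | step 14 | ring A–E aryl formate | COc1cc(OC)c(Oc2cc(OC)c(Oc3cc(OC)c(Oc4cc(OC)c(OC)c(OC)c4Oc4cc(OC)c(OC=O)c(OC)c4)c(OC)c3)c(OC)c2)c(OC)c1
F3 | step 14 | ring A–E phenol | COc1cc(OC)c(Oc2cc(OC)c(Oc3cc(OC)c(Oc4cc(OC)c(OC)c(OC)c4Oc4cc(OC)c(O)c(OC)c4)c(OC)c3)c(OC)c2)c(OC)c1
F4 | step 14 | ring A–F aldehyde | COc1cc(OC)c(Oc2cc(OC)c(Oc3cc(OC)c(Oc4cc(OC)c(OC)c(OC)c4Oc4cc(OC)c(Oc5cc(OC)c(C=O)c(OC)c5)c(OC)c4)c(OC)c3)c(OC)c2)c(OC)c1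
F5 | step 14 | ring A–F aryl formate | COc1cc(OC)c(Oc2cc(OC)c(Oc3cc(OC)c(Oc4cc(OC)c(OC)c(OC)c4Oc4cc(OC)c(Oc5cc(OC)c(OC=O)c(OC)c5)c(OC)c4)c(OC)c3)c(OC)c2)c(OC)c1
F6 | step 14 | ring A–F phenol | COc1cc(OC)c(Oc2cc(OC)c(Oc3cc(OC)c(Oc4cc(OC)c(OC)c(OC)c4Oc4cc(OC)c(Oc5cc(OC)c(O)c(OC)c5)c(OC)c4)c(OC)c3)c(OC)c2)c(OC)c1
F7 | step 14 | ring A–G aldehyde | COc1cc(OC)c(Oc2cc(OC)c(Oc3cc(OC)c(Oc4cc(OC)c(OC)c(OC)c4Oc4cc(OC)c(Oc5cc(OC)c(Oc6cc(OC)c(C=O)c(OC)c6)c(OC)c5)c(OC)c4)c(OC)c3)c(OC)c2)c(OC)c1
F8 | step 14 | ring A–G aryl formate | COc1cc(OC)c(Oc2cc(OC)c(Oc3cc(OC)c(Oc4cc(OC)c(OC)c(OC)c4Oc4cc(OC)c(Oc5cc(OC)c(Oc6cc(OC)c(OC=O)c(OC)c6)c(OC)c5)c(OC)c4)c(OC)c3)c(OC)c2)c(OC)c1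
F9 | step 14 | ring A–G phenol (free OH on G4) | COc1cc(OC)c(Oc2cc(OC)c(Oc3cc(OC)c(Oc4cc(OC)c(OC)c(OC)c4Oc4cc(OC)c(Oc5cc(OC)c(Oc6cc(OC)c(O)c(OC)c6)c(OC)c5)c(OC)c4)c(OC)c3)c(OC)c2)c(OC)c1
F10 | step 15 | heptadecaacetate of the target | CC(=O)Oc1cc(OC(C)=O)c(Oc2cc(OC(C)=O)c(Oc3cc(OC(C)=O)c(Oc4cc(OC(C)=O)c(OC(C)=O)c(OC(C)=O)c4Oc4cc(OC(C)=O)c(Oc5cc(OC(C)=O)c(Oc6cc(OC(C)=O)c(OC(C)=O)c(OC(C)=O)c6)c(OC(C)=O)c5)c(OC(C)=O)c4)c(OC(C)=O)c3)c(OC(C)=O)c2)c(OC(C)=O)c1
F11 | step 6 | α-chloro ether, 2-[chloro(methoxy)methyl]-1-fluoro-3,4,5-trimethoxybenzene (racemic) | COC(Cl)c1c(F)cc(OC)c(OC)c1OC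
F12 | step 6 | 6-fluoro-2,3,4-trimethoxybenzaldehyde | COc1cc(F)c(C=O)c(OC)c1OC
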